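**Plan**

- Retrosynthesis: the unmasking steps come off first (C7–B to C7–OH, O–Si to O–H, C5–Si to C5–H). Ring A and the pyran are then cut together at C4a–C8a, C5–C6 and C7–C8, leaving a chiral 1,7-diyne and ethynyl pinacol boronate.
- The diyne is cut at O1–C8a (ynol ether from a primary alcohol and trichloroethylene) and at C3–C4 (arylacetyl imide plus silylpropargyl bromide). Ring B goes back to 2,4-dihydroxybenzaldehyde.
- Enabling feature: ring A is a benzene fused to the pyran through C4a–C8a, with O1 on C8a and the second oxygen on C7, meta to it. Its six carbons are therefore three alkyne units: O1–C8a≡C8, C4a≡C5 (tied to O1 through C4–C3–C2) and C6≡C7 carrying boron as a latent hydroxyl.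
- Forward order: ring B is decorated first (prenyl ether, silyl ether, Claisen transfer of the 1,1-dimethylallyl group to C5', re-prenylation) and its formyl carbon is homologated to the arylacetic acid. The chain C2–C3–C4 with both alkynes is then attached, the pyran and ring A are closed in one rhodium-catalysed operation, and three unmasking steps follow.
- Stereochemistry: the only stereocentre, C3 (R), is set by alkylation of the (R)-4-benzyloxazolidin-2-one imide and no later step makes or breaks a bond to it.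

Key step: step 12

Remark: Ar in the names below is 5-(2-methylbut-3-en-2-yl)-4-[(3-methylbut-2-en-1-yl)oxy]-2-[(triisopropylsilyl)oxy]phenyl. Isoflavan numbering is used (O1, C2, C3, C4, C4a, C5 to C8, C8a; ring B primed). Compounds 2, 4, 8, 10, 14, 17, 21 and 27 are assumed to be purchased.

**Route**

Step 1
Reactants: 1 2,4-dihydroxybenzaldehyde; 2 prenyl bromide (1-bromo-3-methylbut-2-ene)
Product: 3 2-hydroxy-4-[(3-methylbut-2-en-1-yl)oxy]benzaldehyde
Conditions: K2CO3 (1.05 equiv), acetone, 50 °C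
Reagents that add atoms: prenyl bromide 2, CC(C)=CCBr
Why: Williamson etherification should take place at the 4-hydroxyl only, because the 2-hydroxyl is held in a hydrogen bond to the formyl group and is the less acidic and less nucleophilic of the two.

Step 2
Reactants: 3 2-hydroxy-4-[(3-methylbut-2-en-1-yl)oxy]benzaldehyde; 4 chlorotriisopropylsilane
Product: 5 4-[(3-methylbut-2-en-1-yl)oxy]-2-[(triisopropylsilyl)oxy]benzaldehyde
Conditions: imidazole, DMF, rt → 40 °C
Reagents that add atoms: chlorotriisopropylsilane 4, CC(C)[Si](Cl)(C(C)C)C(C)C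
Why: Silylation of the remaining phenol installs a bulky, base-tolerant protecting group for the whole route and removes the chelate that would otherwise steer the coming rearrangement to C3.

Step 3
Reactants: 5 4-[(3-methylbut-2-en-1-yl)oxy]-2-[(triisopropylsilyl)oxy]benzaldehyde
Product: 7 4-hydroxy-5-(2-methylbut-3-en-2-yl)-2-[(triisopropylsilyl)oxy]benzaldehyde, via ortho-dienone 6 (not isolated)
Conditions: PhNEt2, 180 °C, Ar
Reagents that add atoms: none
Why: The aromatic Claisen rearrangement ([3,3]-sigmatropic shift) of the aryl prenyl ether should deliver the inverted 1,1-dimethylallyl group to C5, which is para to the silyloxy donor and not wedged between two oxygen substituents as C3 is, and dienone 6 then enolises to the phenol.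

Step 4
Reactants: 7 4-hydroxy-5-(2-methylbut-3-en-2-yl)-2-[(triisopropylsilyl)oxy]benzaldehyde; 8 prenol (3-methylbut-2-en-1-ol)
Product: 9 5-(2-methylbut-3-en-2-yl)-4-[(3-methylbut-2-en-1-yl)oxy]-2-[(triisopropylsilyl)oxy]benzaldehyde (Ar–CHO)
Conditions: PPh3, DIAD, THF, 0 °C → rt
Reagents that add atoms: prenol 8, CC(C)=CCO
Why: Mitsunobu etherification of the acidic para-formyl phenol with a primary allylic alcohol should restore the prenyl ether under neutral conditions that spare the aryl silyl ether.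

Step 5
Reactants: 9 Ar–CHO; 10 (methoxymethyl)triphenylphosphonium chloride
Product: 11 1-Ar-2-methoxyethene (E/Z mixture)
Conditions: 10, NaN(SiMe3)2, THF, 0 °C; then 9, 0 °C → rt
Reagents that add atoms: (methoxymethyl)triphenylphosphonium chloride 10, COC[P+](c1ccccc1)(c1ccccc1)c1ccccc1.[Cl-]
Why: Wittig methoxymethylenation of the aldehyde adds the carbon that becomes C2 in the form of an enol ether.

Step 6
Reactants: 11 1-Ar-2-methoxyethene
Product: 12 2-Ar-acetaldehyde
Conditions: 2 M HCl, THF, 40 °C; crude product used directly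
Reagents that add atoms: water, O
Why: Acid-catalysed enol ether hydrolysis (protonation at the benzylic carbon, hydration of the oxocarbenium ion) should give the homologous aldehyde under conditions too mild to cleave the prenyl or silyl ether.

Step 7
Reactants: 12 2-Ar-acetaldehyde
Product: 13 2-Ar-acetic acid
Conditions: NaClO2, NaH2PO4, 2-methyl-2-butene, t-BuOH/H2O, 0 °C → rt
Reagents that add atoms: sodium chlorite, [Na+].[O-]Cl=O
Why: Pinnick oxidation converts the aldehyde to the acid, and the excess alkene scavenger takes up hypochlorous acid before it can attack the electron-rich ring or the side-chain alkenes.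

Step 8
Reactants: 13 2-Ar-acetic acid; 14 (R)-4-benzyloxazolidin-2-one
Product: 16 (R)-4-benzyl-3-(2-Ar-acetyl)oxazolidin-2-one, via mixed pivalic anhydride 15 (not isolated)
Conditions: t-BuCOCl, Et3N, THF, −20 °C; then 14, LiCl, −20 °C → rt
Reagents that add atoms: (R)-4-benzyloxazolidin-2-one 14, O=C1N[C@H](Cc2ccccc2)CO1
Why: N-Acylation of the oxazolidinone through the mixed pivalic anhydride with LiCl/Et3N activation is the standard route to an Evans imide and needs no strong base.

Step 9
Reactants: 16 (R)-4-benzyl-3-(2-Ar-acetyl)oxazolidin-2-one; 17 3-bromo-1-(trimethylsilyl)prop-1-yne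
Product: 19 (R)-4-benzyl-3-[(2R)-2-Ar-5-(trimethylsilyl)pent-4-ynoyl]oxazolidin-2-one, via sodium Z-enolate 18 (not isolated)
Conditions: NaN(SiMe3)2 (1.05 equiv), THF, −78 °C; then 17, −78 → −40 °C; AcOH, −78 °C
Reagents that add atoms: 3-bromo-1-(trimethylsilyl)prop-1-yne 17, C[Si](C)(C)C#CCBr
Why: In this Evans asymmetric alkylation the chelated sodium Z-enolate 18 should be attacked by the reactive propargylic bromide on the face opposite the benzyl group of the (R)-auxiliary, which sets the future C3 as R.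

Step 10
Reactants: 19 (R)-4-benzyl-3-[(2R)-2-Ar-5-(trimethylsilyl)pent-4-ynoyl]oxazolidin-2-one
Product: 20 (2R)-2-Ar-5-(trimethylsilyl)pent-4-yn-1-ol
Conditions: LiBH4, H2O (1 equiv), Et2O, 0 °C
Reagents that add atoms: none
Why: Reductive cleavage of the imide with LiBH4 should give the primary alcohol without epimerising the α-aryl centre and returns the auxiliary.

Step 11
Reactants: 20 (2R)-2-Ar-5-(trimethylsilyl)pent-4-yn-1-ol; 21 trichloroethylene
Product: 26 trimethyl[(4R)-4-Ar-5-(ethynyloxy)pent-1-yn-1-yl]silane (the chiral 1,7-diyne), via potassium alkoxide 22 (not isolated), via E-1,2-dichlorovinyl ether 23 (not isolated), via chloroethynyl ether 24 (not isolated), via lithium acetylide 25 (not isolated)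
Conditions: KH (2 equiv), THF, 0 °C; 21, −50 °C → rt; then n-BuLi (2.5 equiv), −78 → −40 °C; H2O, −78 °C; product kept cold
Reagents that add atoms: trichloroethylene 21, ClC=C(Cl)Cl
Why: In this Greene ynol ether synthesis the alkoxide 22 adds to dichloroacetylene generated from trichloroethylene to give 23, and n-BuLi then effects elimination to 24 and chlorine–lithium exchange to 25, which water protonates.

Step 12
Reactants: 26 trimethyl[(4R)-4-Ar-5-(ethynyloxy)pent-1-yn-1-yl]silane; 27 2-ethynyl-4,4,5,5-tetramethyl-1,3,2-dioxaborolane (ethynyl pinacol boronate)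
Product: 28 (3R)-3-Ar-7-(4,4,5,5-tetramethyl-1,3,2-dioxaborolan-2-yl)-5-(trimethylsilyl)chroman
Conditions: [Rh(cod)2]BF4 (5 mol %), rac-BINAP (5 mol %), H2 then Ar; 27 (3 equiv), CH2Cl2, rt; slow addition of 26
Reagents that add atoms: ethynyl pinacol boronate 27, C#CB1OC(C)(C)C(C)(C)O1
Why: Proposed new method: the cationic monovalent rhodium centre should bind both tethered alkynes of 26 and couple them oxidatively to a trivalent rhodacyclopentadiene, in which the new C4a–C8a bond closes the pyran as the six-membered ring spanned by the tether O1–C2–C3–C4; insertion of 27 into the unhindered Rh–C8 bond and reductive elimination then form C7–C8 and C5–C6, close ring A as a benzene ring and return monovalent rhodium. The closest known reaction type is the rhodium- or cobalt-catalysed [2+2+2] cyclotrimerisation of tethered 1,6- and 1,7-diynes with alkynyl boronates to fused aryl boronates, and heteroatom-substituted alkynes such as ynamides are established partners in such reactions; a 1,7-diyne whose tether ends in an ynol ether oxygen is the untested element. No stereocentre is formed, and C3 is untouched because no bond to it is made or broken. The selectivity needed is regiochemical: the boron-bearing carbon of 27 must bond to C8 and not to C5, and the SiMe3 group on C5 secures this because the alternative would force SiMe3 and the pinacol boronate onto adjacent ring carbons. Cross-reaction over self-trimerisation of 27 or dimerisation of 26 rests on slow addition of 26 to an excess of 27, the prenyl and vinyl alkenes are far poorer ligands than alkynes for the metallacycle, and room temperature protects the ynol ether from retro-ene loss of ketene.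

Step 13
Reactants: 28 (3R)-3-Ar-7-(4,4,5,5-tetramethyl-1,3,2-dioxaborolan-2-yl)-5-(trimethylsilyl)chroman
Product: 29 (3R)-3-Ar-5-(trimethylsilyl)chroman-7-ol
Conditions: NaBO3·4H2O, THF/H2O (1:1), rt
Reagents that add atoms: sodium perborate (NaBO3·4H2O, drawn as the disodium peroxoborate dimer), [Na+].[Na+].O[B-]1(O)OO[B-](O)(O)OO1
Why: Perborate oxidation of the aryl boronate (1,2-shift of the aryl group from boron to oxygen, then hydrolysis) should unveil the 7-hydroxyl without touching the alkenes, the aryl silane or the silyl ether.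

Step 14
Reactants: 29 (3R)-3-Ar-5-(trimethylsilyl)chroman-7-ol
Product: 30 (3R)-3-{2-hydroxy-5-(2-methylbut-3-en-2-yl)-4-[(3-methylbut-2-en-1-yl)oxy]phenyl}-5-(trimethylsilyl)chroman-7-ol
Conditions: Bu4NF, AcOH (1:1), THF, 0 °C → rt
Reagents that add atoms: none
Why: Fluoride-mediated cleavage of the aryl silyl ether, buffered with acetic acid, is fast at low temperature, whereas the unactivated aryl–SiMe3 bond should be inert to fluoride under these conditions.

Step 15
Reactants: 30 (3R)-3-{2-hydroxy-5-(2-methylbut-3-en-2-yl)-4-[(3-methylbut-2-en-1-yl)oxy]phenyl}-5-(trimethylsilyl)chroman-7-ol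
Product: 31 Manuifolin D, (3R)-3-{2-hydroxy-5-(2-methylbut-3-en-2-yl)-4-[(3-methylbut-2-en-1-yl)oxy]phenyl}chroman-7-ol
Conditions: KOSiMe3 (4 equiv), DMSO, H2O (5 equiv), 70 °C, Ar; then NH4Cl (aq)
Reagents that add atoms: none
Why: Base-catalysed protodesilylation of an aryltrimethylsilane in wet DMSO (silanolate adds to silicon, water protonates the ipso carbon) should remove the C5 silyl group, with the excess of base covering the two phenols and the weakly basic medium leaving the prenyl ether and the terminal alkene alone.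

**Compound list**

1 | 2,4-dihydroxybenzaldehyde | O=Cc1ccc(O)cc1O | starting material
2 | prenyl bromide (1-bromo-3-methylbut-2-ene) | CC(C)=CCBr | starting material
3 | 2-hydroxy-4-[(3-methylbut-2-en-1-yl)oxy]benzaldehyde | O=Cc1ccc(OCC=C(C)C)cc1O | intermediate
4 | chlorotriisopropylsilane | CC(C)[Si](Cl)(C(C)C)C(C)C | starting material
5 | 4-[(3-methylbut-2-en-1-yl)oxy]-2-[(triisopropylsilyl)oxy]benzaldehyde | O=Cc1ccc(OCC=C(C)C)cc1O[Si](C(C)C)(C(C)C)C(C)C | intermediate
6 | 4-formyl-6-(2-methylbut-3-en-2-yl)-3-[(triisopropylsilyl)oxy]cyclohexa-2,4-dien-1-one (racemic at C6) | O=CC1=CC(C(C)(C)C=C)C(=O)C=C1O[Si](C(C)C)(C(C)C)C(C)C | intermediate (not isolated)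
7 | 4-hydroxy-5-(2-methylbut-3-en-2-yl)-2-[(triisopropylsilyl)oxy]benzaldehyde | O=Cc1cc(C(C)(C)C=C)c(O)cc1O[Si](C(C)C)(C(C)C)C(C)C | intermediate
8 | prenol (3-methylbut-2-en-1-ol) | CC(C)=CCO | starting material
9 | 5-(2-methylbut-3-en-2-yl)-4-[(3-methylbut-2-en-1-yl)oxy]-2-[(triisopropylsilyl)oxy]benzaldehyde | O=Cc1cc(C(C)(C)C=C)c(OCC=C(C)C)cc1O[Si](C(C)C)(C(C)C)C(C)C | intermediate
10 | (methoxymethyl)triphenylphosphonium chloride | COC[P+](c1ccccc1)(c1ccccc1)c1ccccc1.[Cl-] | starting material
11 | 1-(2-methoxyethenyl)-5-(2-methylbut-3-en-2-yl)-4-[(3-methylbut-2-en-1-yl)oxy]-2-[(triisopropylsilyl)oxy]benzene (E/Z mixture) | COC=Cc1cc(C(C)(C)C=C)c(OCC=C(C)C)cc1O[Si](C(C)C)(C(C)C)C(C)C | intermediate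
12 | 2-Ar-acetaldehyde | O=CCc1cc(C(C)(C)C=C)c(OCC=C(C)C)cc1O[Si](C(C)C)(C(C)C)C(C)C | intermediate
13 | 2-Ar-acetic acid | OC(=O)Cc1cc(C(C)(C)C=C)c(OCC=C(C)C)cc1O[Si](C(C)C)(C(C)C)C(C)C | intermediate
14 | (R)-4-benzyloxazolidin-2-one | O=C1N[C@H](Cc2ccccc2)CO1 | starting material
15 | 2-Ar-acetic pivalic anhydride | CC(C)(C)C(=O)OC(=O)Cc1cc(C(C)(C)C=C)c(OCC=C(C)C)cc1O[Si](C(C)C)(C(C)C)C(C)C | intermediate (not isolated)
16 | (R)-4-benzyl-3-(2-Ar-acetyl)oxazolidin-2-one | O=C(Cc1cc(C(C)(C)C=C)c(OCC=C(C)C)cc1O[Si](C(C)C)(C(C)C)C(C)C)N1[C@H](Cc2ccccc2)COC1=O | intermediate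
17 | 3-bromo-1-(trimethylsilyl)prop-1-yne | C[Si](C)(C)C#CCBr | starting material
18 | sodium Z-enolate of 16 | [Na+].[O-]/C(=C\c1cc(C(C)(C)C=C)c(OCC=C(C)C)cc1O[Si](C(C)C)(C(C)C)C(C)C)N1[C@H](Cc2ccccc2)COC1=O | intermediate (not isolated)
19 | (R)-4-benzyl-3-[(2R)-2-Ar-5-(trimethylsilyl)pent-4-ynoyl]oxazolidin-2-one | C=CC(C)(C)c1cc([C@@H](CC#C[Si](C)(C)C)C(=O)N2[C@H](Cc3ccccc3)COC2=O)c(O[Si](C(C)C)(C(C)C)C(C)C)cc1OCC=C(C)C | intermediate
20 | (2R)-2-Ar-5-(trimethylsilyl)pent-4-yn-1-ol | C=CC(C)(C)c1cc([C@@H](CC#C[Si](C)(C)C)CO)c(O[Si](C(C)C)(C(C)C)C(C)C)cc1OCC=C(C)C | intermediate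
21 | trichloroethylene | ClC=C(Cl)Cl | starting material
22 | potassium alkoxide of 20 | C=CC(C)(C)c1cc([C@@H](CC#C[Si](C)(C)C)C[O-])c(O[Si](C(C)C)(C(C)C)C(C)C)cc1OCC=C(C)C.[K+] | intermediate (not isolated)
23 | (E)-1,2-dichlorovinyl ether of 20 | C=CC(C)(C)c1cc([C@@H](CC#C[Si](C)(C)C)CO/C(Cl)=C\Cl)c(O[Si](C(C)C)(C(C)C)C(C)C)cc1OCC=C(C)C | intermediate (not isolated)
24 | chloroethynyl ether of 20 | C=CC(C)(C)c1cc([C@@H](CC#C[Si](C)(C)C)COC#CCl)c(O[Si](C(C)C)(C(C)C)C(C)C)cc1OCC=C(C)C | intermediate (not isolated)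
25 | lithium acetylide of the ethynyl ether of 20 | C=CC(C)(C)c1cc([C@@H](CC#C[Si](C)(C)C)COC#C[Li])c(O[Si](C(C)C)(C(C)C)C(C)C)cc1OCC=C(C)C | intermediate (not isolated)
26 | trimethyl[(4R)-4-Ar-5-(ethynyloxy)pent-1-yn-1-yl]silane (chiral 1,7-diyne) | C=CC(C)(C)c1cc([C@@H](CC#C[Si](C)(C)C)COC#C)c(O[Si](C(C)C)(C(C)C)C(C)C)cc1OCC=C(C)C | intermediate
27 | 2-ethynyl-4,4,5,5-tetramethyl-1,3,2-dioxaborolane | C#CB1OC(C)(C)C(C)(C)O1 | starting material
28 | (3R)-3-Ar-7-(4,4,5,5-tetramethyl-1,3,2-dioxaborolan-2-yl)-5-(trimethylsilyl)chroman | C=CC(C)(C)c1cc([C@@H]2COc3cc(B4OC(C)(C)C(C)(C)O4)cc([Si](C)(C)C)c3C2)c(O[Si](C(C)C)(C(C)C)C(C)C)cc1OCC=C(C)C | intermediate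
29 | (3R)-3-Ar-5-(trimethylsilyl)chroman-7-ol | C=CC(C)(C)c1cc([C@@H]2COc3cc(O)cc([Si](C)(C)C)c3C2)c(O[Si](C(C)C)(C(C)C)C(C)C)cc1OCC=C(C)C | intermediate
30 | (3R)-3-{2-hydroxy-5-(2-methylbut-3-en-2-yl)-4-[(3-methylbut-2-en-1-yl)oxy]phenyl}-5-(trimethylsilyl)chroman-7-ol | C=CC(C)(C)c1cc([C@@H]2COc3cc(O)cc([Si](C)(C)C)c3C2)c(O)cc1OCC=C(C)C | intermediate
31 | Manuifolin D, (3R)-3-{2-hydroxy-5-(2-methylbut-3-en-2-yl)-4-[(3-methylbut-2-en-1-yl)oxy]phenyl}chroman-7-ol | C=CC(C)(C)c1cc([C@@H]2COc3cc(O)ccc3C2)c(O)cc1OCC=C(C)C | target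

**Step count and risks**

Total: 15 steps. Longest linear sequence: 15 steps (1 → 31).

Steps most likely to fail:

1. Step 12 (proposed new method). The ynol ether may be lost to hydration, oligomerisation or retro-ene fragmentation before the two tethered alkynes couple on rhodium, and insertion of the boronate may proceed with incomplete regiocontrol. The fallback uses known chemistry, sets out from imide 16 and returns to the route at 31; it forms the pyran by classical C–O bond closure onto a ready-made ring A. Commercial 2-bromo-4-hydroxybenzaldehyde is silylated with 4 and imidazole to 2-bromo-4-[(triisopropylsilyl)oxy]benzaldehyde F1, reduced with NaBH4 to {2-bromo-4-[(triisopropylsilyl)oxy]phenyl}methanol F2, and brominated with CBr4/PPh3 to 2-bromo-1-(bromomethyl)-4-[(triisopropylsilyl)oxy]benzene F3. Enolate 18, generated from 16 as in step 9, is alkylated with F3 to the benzylated imide F4, and LiBH4 then releases the primary alcohol F5. An intramolecular palladium-catalysed aryl ether synthesis (Pd(OAc)2, 2-(di-tert-butylphosphino)-1,1'-binaphthyl, Cs2CO3, toluene, 70 °C) closes the pyran to the bis-silyl isoflavan F6, and Bu4NF/AcOH removes both silyl groups to give 31. This path also avoids the protodesilylation of step 15.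

2. Step 11. Migration of the triisopropylsilyl group from the phenolic oxygen to the potassium alkoxide, and alkoxide attack at the alkynyl silicon, may compete with capture of dichloroacetylene. The fallback sets out from alcohol 20 and returns at 26 without ever forming a free potassium alkoxide. Formylation (HCO2H, DCC, DMAP, CH2Cl2) gives the formate F7. Dichloromethylenation of the formyl carbonyl (PPh3, CCl4, THF, 60 °C) gives the 2,2-dichlorovinyl ether F8. n-BuLi (2.2 equiv, −78 °C) then converts it through 24 and 25 into 26 on aqueous quench.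

3. Step 3. The rearrangement may go partly toward C3, the product phenol may isomerise further by the abnormal Claisen pathway to the 1,2-dimethylallyl isomer, or the prenyl group may be lost by C–O heterolysis at 180 °C. The fallback sets out from 1 and returns at 9, replacing steps 1 to 4 by a cross-coupling that builds the quaternary carbon. Bromination (Br2, AcOH) gives 5-bromo-2,4-dihydroxybenzaldehyde F9. K2CO3 and 2 give the 4-prenyl ether F10, and 4 with imidazole gives the silyl ether F11. A branch-selective (γ-selective) Suzuki–Miyaura coupling of F11 with 4,4,5,5-tetramethyl-2-(3-methylbut-2-en-1-yl)-1,3,2-dioxaborolane (Pd(OAc)2, bulky biaryl dialkylphosphine, K3PO4, THF/H2O) then attaches the 1,1-dimethylallyl group at C5 and gives 9.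

**Further compounds**

F1 | step 12 | 2-bromo-4-[(triisopropylsilyl)oxy]benzaldehyde | O=Cc1ccc(O[Si](C(C)C)(C(C)C)C(C)C)cc1Br
F2 | step 12 | {2-bromo-4-[(triisopropylsilyl)oxy]phenyl}methanol | OCc1ccc(O[Si](C(C)C)(C(C)C)C(C)C)cc1Br
F3 | step 12 | 2-bromo-1-(bromomethyl)-4-[(triisopropylsilyl)oxy]benzene | BrCc1ccc(O[Si](C(C)C)(C(C)C)C(C)C)cc1Br
F4 | step 12 | (R)-4-benzyl-3-[(2R)-2-Ar-3-{2-bromo-4-[(triisopropylsilyl)oxy]phenyl}propanoyl]oxazolidin-2-one | C=CC(C)(C)c1cc([C@@H](Cc2ccc(O[Si](C(C)C)(C(C)C)C(C)C)cc2Br)C(=O)N2[C@H](Cc3ccccc3)COC2=O)c(O[Si](C(C)C)(C(C)C)C(C)C)cc1OCC=C(C)C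
F5 | step 12 | (2R)-2-Ar-3-{2-bromo-4-[(triisopropylsilyl)oxy]phenyl}propan-1-ol | C=CC(C)(C)c1cc([C@@H](Cc2ccc(O[Si](C(C)C)(C(C)C)C(C)C)cc2Br)CO)c(O[Si](C(C)C)(C(C)C)C(C)C)cc1OCC=C(C)C
F6 | step 12 | (3R)-3-Ar-7-[(triisopropylsilyl)oxy]chroman | C=CC(C)(C)c1cc([C@@H]2COc3cc(O[Si](C(C)C)(C(C)C)C(C)C)ccc3C2)c(O[Si](C(C)C)(C(C)C)C(C)C)cc1OCC=C(C)C
F7 | step 11 | (2R)-2-Ar-5-(trimethylsilyl)pent-4-yn-1-yl formate | C=CC(C)(C)c1cc([C@@H](CC#C[Si](C)(C)C)COC=O)c(O[Si](C(C)C)(C(C)C)C(C)C)cc1OCC=C(C)C
F8 | step 11 | 2,2-dichlorovinyl ether of 20 | C=CC(C)(C)c1cc([C@@H](CC#C[Si](C)(C)C)COC=C(Cl)Cl)c(O[Si](C(C)C)(C(C)C)C(C)C)cc1OCC=C(C)C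
F9 | step 3 | 5-bromo-2,4-dihydroxybenzaldehyde | O=Cc1cc(Br)c(O)cc1O
F10 | step 3 | 5-bromo-2-hydroxy-4-[(3-methylbut-2-en-1-yl)oxy]benzaldehyde | O=Cc1cc(Br)c(OCC=C(C)C)cc1O
F11 | step 3 | 5-bromo-4-[(3-methylbut-2-en-1-yl)oxy]-2-[(triisopropylsilyl)oxy]benzaldehyde | O=Cc1cc(Br)c(OCC=C(C)C)cc1O[Si](C(C)C)(C(C)C)C(C)C
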